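**Overview.** Labdane numbering is used. Ring A (C1–C5, C10) is cut at its two opposite bonds, C2–C3 and C5–C10, because C1 and C4 each lie between the bond ends: a C1 ketone can make C2 and C10 nucleophilic, and the C19 ester on C4 makes C3 and C5 electrophilic. One pot joins a β-keto sulfone (C10–C1–C2) to a Morita–Baylis–Hillman carbonate (C3–C4–C5, already carrying C6–C13): cinchona-catalysed allylic alkylation forms C5–C10 and sets C5, then a 6-endo Michael addition forms C2–C3. Julia elimination of the sulfone gives the C1=C10 alkene, from which acid closes ring B with the C13 ketone capping C8.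

Key step: step 7

Remark: the sense of induction of the cinchona catalyst in step 7 is assumed by analogy with aryl-substituted Morita–Baylis–Hillman carbonates (the pseudoenantiomeric catalyst (DHQ)2PHAL would be taken if a test run showed the opposite sense); centres written without a descriptor are mixtures that are erased later.

Step 1
Reactants: 1 geranylacetone
Product: 2 geranylacetone ethylene ketal
Conditions: ethylene glycol, pyridinium p-toluenesulfonate (cat.), benzene, reflux, azeotropic removal of water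
Reagents that add atoms: ethylene glycol, OCCO
Why: Acid-catalysed ketalisation masks the C13 ketone (the later terminator of ring B closure) against the hydride, amalgam and amide-base steps; no stereocentre is formed and the mild acid should leave the (E)-alkene untouched.

Step 2
Reactants: 2 geranylacetone ethylene ketal
Product: 4 terminal epoxide of the ketal, via bromohydrin 3 (not isolated)
Conditions: N-bromosuccinimide, THF/H2O, 0 °C; then K2CO3, MeOH, rt
Reagents that add atoms: water, O; N-bromosuccinimide, O=C1CCC(=O)N1Br (its bromine stays only in 3)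
Why: Bromohydrin formation in aqueous THF followed by base-induced ring closure is the standard way to epoxidise only the terminal trisubstituted alkene of a polyprenyl chain; the oxirane centre is racemic and is excised in step 3.

Step 3
Reactants: 4 terminal epoxide of the ketal
Product: 5 ketal aldehyde (C5 to C13 chain)
Conditions: H5IO6, THF/H2O, 0 °C
Reagents that add atoms: none
Why: Periodic acid hydrates the epoxide and cleaves the glycol (Malaprade-type cleavage), releasing acetone and the C5 aldehyde; brief exposure at 0 °C should spare the dioxolane and no stereocentre is involved.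

Step 4
Reactants: 5 ketal aldehyde; 6 methyl acrylate
Product: 7 Morita–Baylis–Hillman alcohol (racemic)
Conditions: 1,4-diazabicyclo[2.2.2]octane (1 equiv), MeOH, rt
Reagents that add atoms: none
Why: The Morita–Baylis–Hillman reaction joins C5 to C4 of the acrylate, which brings in C3, C4 and the C19 carboxyl carbon; the carbinol centre is racemic and is erased in step 7 when the allyl ammonium ion forms.

Step 5
Reactants: 7 Morita–Baylis–Hillman alcohol
Product: 8 Morita–Baylis–Hillman tert-butyl carbonate (racemic)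
Conditions: Boc2O, 4-(dimethylamino)pyridine (cat.), CH2Cl2, 0 °C to rt
Reagents that add atoms: di-tert-butyl dicarbonate, CC(C)(C)OC(=O)OC(=O)OC(C)(C)C
Why: Acylation of the secondary allylic alcohol gives the carbonate whose ionisation releases tert-butoxide, the base needed in step 7; no new stereocentre is formed.

Step 6
Reactants: 9 3-chlorobutan-2-one; 10 sodium benzenesulfinate
Product: 11 3-(phenylsulfonyl)butan-2-one
Conditions: DMF, rt
Reagents that add atoms: none
Why: SN2 displacement of the α-chloro ketone by the sulfur of the sulfinate gives the β-keto sulfone, a C–H acid that reacts first through C10 and then through C2; its methine is racemic and configurationally labile.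

Step 7
Reactants: 8 Morita–Baylis–Hillman tert-butyl carbonate; 11 3-(phenylsulfonyl)butan-2-one
Product: 13 ring A keto sulfone ester, via allylation adduct 12 (not isolated)
Conditions: hydroquinidine 1,4-phthalazinediyl diether, (DHQD)2PHAL (10 mol %), toluene, rt; then KOt-Bu (0.3 equiv), THF, 0 °C
Reagents that add atoms: none
Why: Mechanism: the quinuclidine nitrogen of the catalyst adds to C3 in an SN2′ step, CO2 and tert-butoxide leave, the butoxide deprotonates 11 and the sulfonyl-stabilised carbanion attacks C5 of the chiral allyl ammonium ion in a second SN2′ step that forms C5–C10 and regenerates the acrylate, after which KOt-Bu makes the methyl ketone enolate, whose C2 adds to C3. The closest known reaction type is the Lewis-base-catalysed asymmetric allylic alkylation of Morita–Baylis–Hillman carbonates with 1,3-dicarbonyl-type C–H acids, continued by an intramolecular Michael addition (a formal [3+3] annulation). Ring A closes in the 6-endo-trig mode, C3 and C4 both ending inside the ring. C5 is set by the cinchona catalyst, which shields one face of the allyl ammonium ion; C10 and C4 arise as mixtures, which is harmless because C10 becomes sp2 in step 10 and C4 is set anew through its enolate in step 11. The step needs attack at C5 and not at C3, carbon and not oxygen alkylation, and conjugate addition instead of Claisen attack on the ester: the double SN2′ course, the soft carbanion and the reversibility of the oxygen-centred and acyl pathways should secure these, and C2 is the only enolisable carbon of the ketone because C10 is quaternary.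

Step 8
Reactants: 13 ring A keto sulfone ester
Product: 14 β-hydroxy sulfone
Conditions: NaBH4, CeCl3·7H2O, MeOH, −40 °C
Reagents that add atoms: none
Why: Luche-type borohydride reduction of the hindered ketone (the cerium salt keeps the medium non-basic, avoiding retro-Claisen opening) gives the β-hydroxy sulfone; the new C1 carbinol may be a mixture because C1 and C10 both become sp2 in step 10.

Step 9
Reactants: 14 β-hydroxy sulfone
Product: 15 β-acetoxy sulfone
Conditions: Ac2O, pyridine, 4-(dimethylamino)pyridine (cat.), rt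
Reagents that add atoms: acetic anhydride, CC(=O)OC(C)=O
Why: Nucleophile-catalysed acetylation turns the hydroxyl into the leaving group of the Julia–Lythgoe sequence; no stereocentre is created.

Step 10
Reactants: 15 β-acetoxy sulfone
Product: 16 cyclohexene ester with the C1=C10 alkene
Conditions: Na/Hg (6 %), Na2HPO4, THF/MeOH, −20 °C
Reagents that add atoms: none
Why: Julia–Lythgoe reductive elimination: electron transfer cleaves the C10–S bond and the carbanion expels acetate, which places the alkene regiospecifically at C1=C10 whatever the configuration at C1 or C10, while C5 is untouched.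

Step 11
Reactants: 16 cyclohexene ester
Product: 18 C4-methylated dienyl ketone, via methylated ketal 17 (not isolated)
Conditions: LiN(i-Pr)2, THF, −78 °C; MeI, −78 to 0 °C; then 1 M HCl, THF, rt
Reagents that add atoms: iodomethane, CI
Why: Ester enolate alkylation: allylic 1,3-strain in the enolate pushes the C5 side chain pseudoaxial so that iodomethane should enter anti to it, giving 4α-CH3/4β-CO2CH3 (C4 S), and the acidic work-up removes the dioxolane (acetal hydrolysis).

Step 12
Reactants: 18 C4-methylated dienyl ketone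
Product: 20 bicyclic 8α-hydroxy ketone, via bicyclic enol ether 19 (not isolated)
Conditions: ClSO3H, 2-nitropropane, −78 °C; then 1 M HCl, THF/H2O, rt
Reagents that add atoms: water, O
Why: Brønsted-acid-initiated cationic polyene-type cyclisation with carbonyl-oxygen termination (the reaction type that turns farnesylacetone into a bicyclic enol ether): protonation at C1 gives the C10 cation, the (E)-alkene adds through C9 in a chair-like anti fashion with the C5 chain equatorial (trans ring fusion, 10β-CH3, 9β side chain), the ketone oxygen caps C8 from the α face, and aqueous acid then hydrolyses the enol ether to the 8α-hydroxy ketone.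

Step 13
Reactants: 20 bicyclic 8α-hydroxy ketone
Product: 21 triethylsilyl ether
Conditions: Et3SiOTf, 2,6-lutidine, CH2Cl2, −78 °C
Reagents that add atoms: triethylsilyl trifluoromethanesulfonate, CC[Si](CC)(CC)OS(=O)(=O)C(F)(F)F
Why: Silylation of the tertiary alcohol with a silyl triflate prevents alkoxide or hemiketal interference in the enolisation and leaves a single free hydroxyl later; no stereocentre changes.

Step 14
Reactants: 21 triethylsilyl ether
Product: 22 vinyl triflate
Conditions: KN(SiMe3)2, THF, −78 °C; then PhNTf2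
Reagents that add atoms: N-phenylbis(trifluoromethanesulfonimide), O=S(=O)(N(c1ccccc1)S(=O)(=O)C(F)(F)F)C(F)(F)F
Why: Kinetic deprotonation of the methyl ketone on its methyl side (C16) by the bulky amide base and O-sulfonylation of the enolate give the 2-alkyl vinyl triflate; the C19 ester has no α-hydrogen and cannot interfere.

Step 15
Reactants: 22 vinyl triflate
Product: 23 diene ester
Conditions: tributyl(vinyl)stannane, Pd(PPh3)4 (5 mol %), LiCl, THF, 65 °C
Reagents that add atoms: tributyl(vinyl)stannane, C=C[Sn](CCCC)(CCCC)CCCC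
Why: Stille cross-coupling of the vinyl triflate with the vinylstannane, assisted by LiCl, builds the 2-substituted 1,3-diene C13(=C16)–C14=C15 under neutral conditions; no stereocentre is involved.

Step 16
Reactants: 23 diene ester
Product: 24 C19 primary alcohol
Conditions: LiAlH4, THF, 0 °C to rt
Reagents that add atoms: none
Why: Hydride reduction of the hindered axial ester gives the neopentyl primary alcohol C19–OH; the diene and the silyl ether are inert to LiAlH4.

Step 17
Reactants: 25 (E)-ferulic acid
Product: 27 phenol-silylated ferulic acid, via bis-silylated ferulate 26 (not isolated)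
Conditions: t-BuMe2SiCl (2.5 equiv), imidazole, DMF, rt; then K2CO3, THF/MeOH/H2O, rt; acidification
Reagents that add atoms: tert-butyldimethylsilyl chloride, CC(C)(C)[Si](C)(C)Cl
Why: Exhaustive silylation of phenol and acid followed by selective solvolysis of the labile silyl ester gives the phenol-protected acid, so that only the carboxyl group can be activated in step 18.

Step 18
Reactants: 24 C19 primary alcohol; 27 phenol-silylated ferulic acid
Product: 28 doubly silylated target
Conditions: EDC·HCl, 4-(dimethylamino)pyridine, CH2Cl2, rt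
Reagents that add atoms: none
Why: Carbodiimide/aminopyridine (Steglich) esterification acylates the only free hydroxyl, the primary C19–OH, with retention of the (E)-cinnamate geometry.

Step 19
Reactants: 28 doubly silylated target
Product: 29 target CNP0142252.1
Conditions: Bu4NF, AcOH, THF, rt
Reagents that add atoms: none
Why: Fluoride-mediated desilylation, buffered with acetic acid to protect the cinnamate ester, removes the phenolic silyl group and the tertiary triethylsilyl ether and should release the target with all stereocentres untouched.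

**Compound list**

1 | geranylacetone, (5E)-6,10-dimethylundeca-5,9-dien-2-one | CC(=O)CC/C=C(\C)CCC=C(C)C | starting material
2 | 2-[(3E)-4,8-dimethylnona-3,7-dien-1-yl]-2-methyl-1,3-dioxolane | CC1(CC/C=C(\C)CCC=C(C)C)OCCO1 | intermediate
3 | (6E)-3-bromo-2,6-dimethyl-9-(2-methyl-1,3-dioxolan-2-yl)non-6-en-2-ol, racemic | CC1(CC/C=C(\C)CCC(Br)C(C)(C)O)OCCO1 | intermediate
4 | 2-[(3E)-6-(3,3-dimethyloxiran-2-yl)-4-methylhex-3-en-1-yl]-2-methyl-1,3-dioxolane, racemic oxirane | CC1(CC/C=C(\C)CCC2OC2(C)C)OCCO1 | intermediate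
5 | (4E)-4-methyl-7-(2-methyl-1,3-dioxolan-2-yl)hept-4-enal | CC1(CC/C=C(\C)CCC=O)OCCO1 | intermediate
6 | methyl acrylate | C=CC(=O)OC | starting material
7 | methyl (6E)-3-hydroxy-6-methyl-2-methylidene-9-(2-methyl-1,3-dioxolan-2-yl)non-6-enoate, racemic | C=C(C(=O)OC)C(O)CC/C(C)=C/CCC1(C)OCCO1 | intermediate
8 | methyl (6E)-3-[(tert-butoxycarbonyl)oxy]-6-methyl-2-methylidene-9-(2-methyl-1,3-dioxolan-2-yl)non-6-enoate, racemic | C=C(C(=O)OC)C(OC(=O)OC(C)(C)C)CC/C(C)=C/CCC1(C)OCCO1 | intermediate
9 | 3-chlorobutan-2-one | CC(=O)C(C)Cl | starting material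
10 | sodium benzenesulfinate | [Na+].[O-]S(=O)c1ccccc1 | starting material
11 | 3-(phenylsulfonyl)butan-2-one, racemic | CC(=O)C(C)S(=O)(=O)c1ccccc1 | intermediate
12 | methyl (3S,6E)-6-methyl-2-methylidene-9-(2-methyl-1,3-dioxolan-2-yl)-3-[3-oxo-2-(phenylsulfonyl)butan-2-yl]non-6-enoate, epimers at the sulfonyl carbon | CC(=O)C(C)(S(=O)(=O)c1ccccc1)[C@H](C(=C)C(=O)OC)CC/C(C)=C/CCC1(C)OCCO1 | intermediate
13 | methyl (2S)-3-methyl-2-[(3E)-3-methyl-6-(2-methyl-1,3-dioxolan-2-yl)hex-3-en-1-yl]-4-oxo-3-(phenylsulfonyl)cyclohexane-1-carboxylate, epimers at ring C1 and C3 | COC(=O)C1CCC(=O)C(C)(S(=O)(=O)c2ccccc2)[C@H]1CC/C(C)=C/CCC3(C)OCCO3 | intermediate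
14 | methyl (2S)-4-hydroxy-3-methyl-2-[(3E)-3-methyl-6-(2-methyl-1,3-dioxolan-2-yl)hex-3-en-1-yl]-3-(phenylsulfonyl)cyclohexane-1-carboxylate, epimers at ring C1, C3 and C4 | COC(=O)C1CCC(O)C(C)(S(=O)(=O)c2ccccc2)[C@H]1CC/C(C)=C/CCC3(C)OCCO3 | intermediate
15 | methyl (2S)-4-acetoxy-3-methyl-2-[(3E)-3-methyl-6-(2-methyl-1,3-dioxolan-2-yl)hex-3-en-1-yl]-3-(phenylsulfonyl)cyclohexane-1-carboxylate, epimers at ring C1, C3 and C4 | COC(=O)C1CCC(OC(C)=O)C(C)(S(=O)(=O)c2ccccc2)[C@H]1CC/C(C)=C/CCC3(C)OCCO3 | intermediate
16 | methyl (2S)-3-methyl-2-[(3E)-3-methyl-6-(2-methyl-1,3-dioxolan-2-yl)hex-3-en-1-yl]cyclohex-3-ene-1-carboxylate, epimers at ring C1 | COC(=O)C1CCC=C(C)[C@H]1CC/C(C)=C/CCC2(C)OCCO2 | intermediate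
17 | methyl (1S,2R)-1,3-dimethyl-2-[(3E)-3-methyl-6-(2-methyl-1,3-dioxolan-2-yl)hex-3-en-1-yl]cyclohex-3-ene-1-carboxylate | COC(=O)[C@@]1(C)CCC=C(C)[C@H]1CC/C(C)=C/CCC2(C)OCCO2 | intermediate
18 | methyl (1S,2R)-1,3-dimethyl-2-[(3E)-3-methyl-7-oxooct-3-en-1-yl]cyclohex-3-ene-1-carboxylate | COC(=O)[C@@]1(C)CCC=C(C)[C@H]1CC/C(C)=C/CCC(C)=O | intermediate
19 | methyl 8α,13-epoxy-14,15-dinorlabd-12-en-19-oate (5α-H, 9α-H, 10β-CH3, 4α-CH3) | CC1=CC[C@@H]2[C@@]3(C)CCC[C@](C)(C(=O)OC)[C@@H]3CC[C@@]2(C)O1 | intermediate
20 | methyl 8α-hydroxy-13-oxo-14,15-dinorlabdan-19-oate | CC(=O)CC[C@@H]1[C@@]2(C)CCC[C@](C)(C(=O)OC)[C@@H]2CC[C@@]1(C)O | intermediate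
21 | methyl 13-oxo-8α-(triethylsilyloxy)-14,15-dinorlabdan-19-oate | CC(=O)CC[C@@H]1[C@@]2(C)CCC[C@](C)(C(=O)OC)[C@@H]2CC[C@@]1(C)O[Si](CC)(CC)CC | intermediate
22 | methyl 8α-(triethylsilyloxy)-13-(trifluoromethylsulfonyloxy)-14,15-dinorlabd-13(16)-en-19-oate | C=C(OS(=O)(=O)C(F)(F)F)CC[C@@H]1[C@@]2(C)CCC[C@](C)(C(=O)OC)[C@@H]2CC[C@@]1(C)O[Si](CC)(CC)CC | intermediate
23 | methyl 8α-(triethylsilyloxy)labda-13(16),14-dien-19-oate | C=CC(=C)CC[C@@H]1[C@@]2(C)CCC[C@](C)(C(=O)OC)[C@@H]2CC[C@@]1(C)O[Si](CC)(CC)CC | intermediate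
24 | 8α-(triethylsilyloxy)labda-13(16),14-dien-19-ol | C=CC(=C)CC[C@@H]1[C@@]2(C)CCC[C@](C)(CO)[C@@H]2CC[C@@]1(C)O[Si](CC)(CC)CC | intermediate
25 | (E)-ferulic acid | COc1cc(/C=C/C(=O)O)ccc1O | starting material
26 | tert-butyldimethylsilyl (E)-3-[4-(tert-butyldimethylsilyloxy)-3-methoxyphenyl]prop-2-enoate | COc1cc(/C=C/C(=O)O[Si](C)(C)C(C)(C)C)ccc1O[Si](C)(C)C(C)(C)C | intermediate
27 | (E)-3-[4-(tert-butyldimethylsilyloxy)-3-methoxyphenyl]prop-2-enoic acid | COc1cc(/C=C/C(=O)O)ccc1O[Si](C)(C)C(C)(C)C | intermediate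
28 | 8α-(triethylsilyloxy)labda-13(16),14-dien-19-yl (E)-3-[4-(tert-butyldimethylsilyloxy)-3-methoxyphenyl]prop-2-enoate | C=CC(=C)CC[C@@H]1[C@@]2(C)CCC[C@](C)(COC(=O)/C=C/c3ccc(O[Si](C)(C)C(C)(C)C)c(OC)c3)[C@@H]2CC[C@@]1(C)O[Si](CC)(CC)CC | intermediate
29 | 8α-hydroxylabda-13(16),14-dien-19-yl (E)-ferulate, (4S,5R,8R,9R,10S), CNP0142252.1 | C=CC(=C)CC[C@@H]1[C@@]2(C)CCC[C@](C)(COC(=O)/C=C/c3ccc(O)c(OC)c3)[C@@H]2CC[C@@]1(C)O | target

**Step count.** Total: 19 steps. Longest linear sequence: 17 steps (steps 1–5, 7–16, 18 and 19, from geranylacetone 1).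

**Steps most likely to fail and their fallbacks**

Step 7. The hindered sulfonyl carbanion may attack the alkyl-substituted allyl ammonium ion slowly or with poor facial selectivity, so that enantiocontrol at C5 is lost. The fallback sets out from 5 and comes back at 13. Wittig reaction of 5 with (triphenylphosphoranylidene)acetaldehyde would give (2E,6E)-6-methyl-9-(2-methyl-1,3-dioxolan-2-yl)nona-2,6-dienal F1. Iminium-catalysed Michael addition of 11 to F1, with the enantiomer of α,α-diphenylprolinol trimethylsilyl ether that delivers the 3S centre, would give the Michael aldehyde F2. Amine-catalysed α-methylenation with aqueous formaldehyde would give the 2-methylidene aldehyde F3. Catalytic KOt-Bu would close ring A by the same 6-endo Michael addition to the keto aldehyde F4. Oxidation with NaClO2/NaH2PO4/2-methyl-2-butene would give the carboxylic acid F5, and trimethylsilyldiazomethane would give 13.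

Step 12. Protonation may start at the side-chain alkene with premature capture of the C8 cation by the ketone, the C10 cation may be intercepted by the C19 ester carbonyl, and loss of the C5 proton from the C10 cation would erode the C5 configuration. The fallback sets out from 14 and comes back at 20. Dehydration of 14 with methyl N-(triethylammoniumsulfonyl)carbamate would give the tertiary allylic sulfone F6 (C1=C2 alkene). Enolate methylation (LiN(i-Pr)2, MeI) would give the C4-methylated allylic sulfone ketal F7, and dilute HCl the allylic sulfone ketone F8. Ionisation of the allylic sulfone with EtAlCl2 in CH2Cl2 at −78 °C would generate the C10–C1–C2 allyl cation at the intended site only and without Brønsted acid. The same chair-like closure and an aqueous acid work-up would give the Δ1-unsaturated hydroxy ketone F9, and hydrogenation (H2, Pd/C) would give 20.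

Step 11. The enolate methylation on the flexible monocycle may show poor facial selectivity. The fallback sets out from 16 and comes back at 23. Hydrolysis of the ketal (1 M HCl, THF) would give the unmethylated dienyl ketone F10. Cyclisation as in step 12 would give the 4-unsubstituted bicyclic hydroxy ketone F11. Silylation as in step 13 would give the silyl ether F12. Triflation as in step 14 would give the vinyl triflate F13, the ketone being more acidic than the hindered ester. Stille coupling as in step 15 would give the diene ester F14. Methylation of the ester enolate of F14 (LiN(i-Pr)2, MeI) in the rigid trans-decalin, where the axial C10 methyl blocks the β face, would give 23.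

Further compounds
F1 | step 7 | (2E,6E)-6-methyl-9-(2-methyl-1,3-dioxolan-2-yl)nona-2,6-dienal | O=C/C=C/CC/C(C)=C/CCC1(C)OCCO1
F2 | step 7 | (3S,6E)-6-methyl-9-(2-methyl-1,3-dioxolan-2-yl)-3-[3-oxo-2-(phenylsulfonyl)butan-2-yl]non-6-enal | O=CC[C@H](CC/C(C)=C/CCC1(C)OCCO1)C(C)(C(C)=O)S(=O)(=O)c1ccccc1
F3 | step 7 | (3S,6E)-6-methyl-2-methylidene-9-(2-methyl-1,3-dioxolan-2-yl)-3-[3-oxo-2-(phenylsulfonyl)butan-2-yl]non-6-enal | O=CC(=C)[C@H](CC/C(C)=C/CCC1(C)OCCO1)C(C)(C(C)=O)S(=O)(=O)c1ccccc1
F4 | step 7 | (2S)-3-methyl-2-[(3E)-3-methyl-6-(2-methyl-1,3-dioxolan-2-yl)hex-3-en-1-yl]-4-oxo-3-(phenylsulfonyl)cyclohexane-1-carbaldehyde | O=CC1CCC(=O)C(C)(S(=O)(=O)c2ccccc2)[C@H]1CC/C(C)=C/CCC3(C)OCCO3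
F5 | step 7 | (2S)-3-methyl-2-[(3E)-3-methyl-6-(2-methyl-1,3-dioxolan-2-yl)hex-3-en-1-yl]-4-oxo-3-(phenylsulfonyl)cyclohexane-1-carboxylic acid | OC(=O)C1CCC(=O)C(C)(S(=O)(=O)c2ccccc2)[C@H]1CC/C(C)=C/CCC3(C)OCCO3
F6 | step 12 | methyl (2S)-3-methyl-2-[(3E)-3-methyl-6-(2-methyl-1,3-dioxolan-2-yl)hex-3-en-1-yl]-3-(phenylsulfonyl)cyclohex-4-ene-1-carboxylate | COC(=O)C1CC=CC(C)(S(=O)(=O)c2ccccc2)[C@H]1CC/C(C)=C/CCC3(C)OCCO3
F7 | step 12 | methyl (1S,2S)-1,3-dimethyl-2-[(3E)-3-methyl-6-(2-methyl-1,3-dioxolan-2-yl)hex-3-en-1-yl]-3-(phenylsulfonyl)cyclohex-4-ene-1-carboxylate | COC(=O)[C@@]1(C)CC=CC(C)(S(=O)(=O)c2ccccc2)[C@H]1CC/C(C)=C/CCC3(C)OCCO3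
F8 | step 12 | methyl (1S,2S)-1,3-dimethyl-2-[(3E)-3-methyl-7-oxooct-3-en-1-yl]-3-(phenylsulfonyl)cyclohex-4-ene-1-carboxylate | COC(=O)[C@@]1(C)CC=CC(C)(S(=O)(=O)c2ccccc2)[C@H]1CC/C(C)=C/CCC(C)=O
F9 | step 12 | methyl 8α-hydroxy-13-oxo-14,15-dinorlabd-1-en-19-oate | CC(=O)CC[C@@H]1[C@@]2(C)C=CC[C@](C)(C(=O)OC)[C@@H]2CC[C@@]1(C)O
F10 | step 11 | methyl (2S)-3-methyl-2-[(3E)-3-methyl-7-oxooct-3-en-1-yl]cyclohex-3-ene-1-carboxylate | COC(=O)C1CCC=C(C)[C@H]1CC/C(C)=C/CCC(C)=O
F11 | step 11 | methyl 8α-hydroxy-13-oxo-14,15,18-trinorlabdan-19-oate, epimers at C4 | CC(=O)CC[C@@H]1[C@@]2(C)CCCC(C(=O)OC)[C@@H]2CC[C@@]1(C)O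
F12 | step 11 | methyl 13-oxo-8α-(triethylsilyloxy)-14,15,18-trinorlabdan-19-oate | CC(=O)CC[C@@H]1[C@@]2(C)CCCC(C(=O)OC)[C@@H]2CC[C@@]1(C)O[Si](CC)(CC)CC
F13 | step 11 | methyl 8α-(triethylsilyloxy)-13-(trifluoromethylsulfonyloxy)-14,15,18-trinorlabd-13(16)-en-19-oate | C=C(OS(=O)(=O)C(F)(F)F)CC[C@@H]1[C@@]2(C)CCCC(C(=O)OC)[C@@H]2CC[C@@]1(C)O[Si](CC)(CC)CC
F14 | step 11 | methyl 8α-(triethylsilyloxy)-18-norlabda-13(16),14-dien-19-oate | C=CC(=C)CC[C@@H]1[C@@]2(C)CCCC(C(=O)OC)[C@@H]2CC[C@@]1(C)O[Si](CC)(CC)CC
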